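**Retrosynthetic overview**
1. Target 20 ⇒ acid 17. The 1,2-dioxane is the only ring and is closed last, by acid/MeOH peroxy-ketalization of a masked (3S)-3-hydroperoxy-6-oxo acid; C6 is set thermodynamically.
2. 17 ⇒ keto-enal 12 + hydroperoxy ketal 15. The C3–O bond and the C3 stereocentre come from an amine-catalysed asymmetric peroxy-Michael addition, then CHO → CO2H in the same flask.
3. 12 ⇒ keto aldehyde 10 + C2 formyl ylide 11 (Wittig); 10 ⇒ enyne nitrile 5 + C3 acetal Grignard reagent (from 6).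
4. 5 ⇒ (E)-vinyl iodide 3 + hex-5-ynenitrile 4 (Sonogashira); 3 ⇐ undec-1-yne 1.

**Assumptions**
- Ring atoms are numbered O1–O2–C3–C4–C5–C6 (C3 bears CH2CO2H, C6 bears OMe and the side chain). In this numbering the target is (3S,6R), with OMe cis to CH2CO2H. Open-chain compounds use fatty-acid numbering (C1 = carboxyl or formyl carbon).
- 2-Methoxypropan-2-yl hydroperoxide is not a catalogue item, so it is made in step 5.
- All peroxide steps are run on small scale behind a shield.

**Route**

Step 1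
Reactants: 1 undec-1-yne
Product: 3 (E)-1-iodoundec-1-ene, via alkenylalane 2 (not isolated)
Conditions: i-Bu2AlH (1.05 equiv), hexane, 50 °C, 4 h; then I2 (1.1 equiv), THF, −50 °C → rt
Reagents that add atoms: iodine, II
Why: Zweifel hydroalumination–iodinolysis: syn addition of Al–H to the terminal alkyne gives only the (E)-alkenylalane, and iodine cleaves the vinyl C–Al bond with retention, so the E alkene of the target is fixed here.

Step 2
Reactants: 3 (E)-1-iodoundec-1-ene; 4 hex-5-ynenitrile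
Product: 5 (E)-heptadec-7-en-5-ynenitrile
Conditions: PdCl2(PPh3)2 (2 mol %), CuI (4 mol %), Et3N (3 equiv), degassed THF, rt
Reagents that add atoms: none
Why: Sonogashira coupling, which keeps the geometry of the vinyl iodide and tolerates the nitrile.

Step 3
Reactants: 5 (E)-heptadec-7-en-5-ynenitrile; 6 2-(2-bromoethyl)-1,3-dioxolane
Product: 10 (E)-4-oxoicos-10-en-8-ynal, via Grignard reagent 7 (not isolated), via N-magnesio ketimine 8 (not isolated), via keto dioxolane 9 (not isolated)
Conditions: 6, Mg turnings, THF, 25–30 °C; add 5, CuBr·SMe2 (5 mol %), THF, 25–35 °C; then 2 M aq HCl/THF (1:1), rt, until ketimine and dioxolane are both cleaved; use crude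
Reagents that add atoms: water, O; magnesium, [Mg] (kept only in 7 and 8)
Why: Copper-catalysed Grignard addition to a nitrile stops at the N-magnesio ketimine, so no over-addition occurs, and one aqueous acid work-up hydrolyses both the ketimine and the dioxolane to give the 1,4-keto aldehyde.

Step 4
Reactants: 10 (E)-4-oxoicos-10-en-8-ynal; 11 (triphenylphosphoranylidene)acetaldehyde
Product: 12 (2E,12E)-6-oxodocosa-2,12-dien-10-ynal
Conditions: 11 (1.1 equiv), toluene, 70 °C
Reagents that add atoms: none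
Why: Wittig olefination with a stabilised formyl ylide, which reacts with the aldehyde but not the ketone and gives the (E)-enal.

Step 5
Reactants: 13 2,3-dimethylbut-2-ene
Product: 15 2-methoxypropan-2-yl hydroperoxide, via acetone O-oxide 14 (not isolated)
Conditions: O3, CH2Cl2/MeOH (4:1), −78 °C; N2 purge; concentrate cold; store and use as a solution
Reagents that add atoms: ozone, [O-][O+]=O; methanol, CO
Why: Criegee ozonolysis in methanol: the carbonyl oxide 14 is trapped by methanol to give the hydroperoxy ketal, an acid-removable carrier of one O–O–H unit.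

Step 6
Reactants: 12 (2E,12E)-6-oxodocosa-2,12-dien-10-ynal; 15 2-methoxypropan-2-yl hydroperoxide
Product: 17 (3S,12E)-3-[(2-methoxypropan-2-yl)peroxy]-6-oxodocos-12-en-10-ynoic acid, via peroxy aldehyde 16 (not isolated)
Conditions: 15 (2 equiv), (R)-2-[diphenyl(trimethylsilyloxy)methyl]pyrrolidine (20 mol %), PhCO2H (20 mol %), toluene, 0 °C; then same flask: t-BuOH/H2O, 2-methylbut-2-ene (20 equiv), NaH2PO4, NaClO2, 0 °C
Reagents that add atoms: sodium chlorite, [Na+].[O-]Cl=O
Why: Iminium-catalysed enantioselective peroxy-Michael addition (diarylprolinol silyl ether catalysis, a known reaction type for enals and alkyl hydroperoxides) followed in the same flask by Pinnick oxidation: the hydroperoxide adds to the β-carbon of the s-trans E-iminium ion on the face opposite the diphenyl(silyloxy)methyl group, which for the (R)-catalyst gives 3S, while benzoic acid protonates the enamine before it can close to the epoxide and the immediate oxidation removes the aldehyde so that retro-Michael erosion of ee is avoided.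

Step 7
Reactants: 17 (3S,12E)-3-[(2-methoxypropan-2-yl)peroxy]-6-oxodocos-12-en-10-ynoic acid
Product: 20 2-[(3S,6R)-6-[(6E)-hexadec-6-en-4-yn-1-yl]-6-methoxy-1,2-dioxan-3-yl]acetic acid, via hydroperoxy keto acid 18 (not isolated), via peroxy hemiketal 19 (not isolated)
Conditions: PPTS (0.2 equiv), anhydrous MeOH (0.05 M), 0 °C → rt; Et3N quench; resubmit any minor C6 epimer
Reagents that add atoms: methanol, CO
Why: Biomimetic peroxy-ketalization cascade (acid-catalysed transketalization of the 2-methoxyprop-2-yl peroxide, 6-exo addition of the freed C3 hydroperoxide to the C6 ketone, then exchange of the hemiketal OH for OMe): C3 is untouched, and C6 equilibrates through the ring peroxycarbenium ion to the 6R epimer, which has OMe axial (anomeric effect) and both carbon substituents equatorial.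

**Compound list**
1 | undec-1-yne | CCCCCCCCCC#C | starting material
2 | (E)-undec-1-en-1-yl-bis(2-methylpropyl)alumane | CCCCCCCCC/C=C/[Al](CC(C)C)CC(C)C | intermediate (not isolated)
3 | (E)-1-iodoundec-1-ene | CCCCCCCCC/C=C/I | intermediate
4 | hex-5-ynenitrile | C#CCCCC#N | starting material
5 | (E)-heptadec-7-en-5-ynenitrile | CCCCCCCCC/C=C/C#CCCCC#N | intermediate
6 | 2-(2-bromoethyl)-1,3-dioxolane | BrCCC1OCCO1 | starting material
7 | [2-(1,3-dioxolan-2-yl)ethyl]magnesium bromide | Br[Mg]CCC1OCCO1 | intermediate (not isolated)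
8 | (E)-1-(1,3-dioxolan-2-yl)nonadec-9-en-7-yn-3-imine N-magnesium bromide | CCCCCCCCC/C=C/C#CCCCC(CCC1OCCO1)=N[Mg]Br | intermediate (not isolated)
9 | (E)-1-(1,3-dioxolan-2-yl)nonadec-9-en-7-yn-3-one | CCCCCCCCC/C=C/C#CCCCC(=O)CCC1OCCO1 | intermediate (not isolated)
10 | (E)-4-oxoicos-10-en-8-ynal | CCCCCCCCC/C=C/C#CCCCC(=O)CCC=O | intermediate
11 | (triphenylphosphoranylidene)acetaldehyde | O=CC=P(c1ccccc1)(c1ccccc1)c1ccccc1 | starting material
12 | (2E,12E)-6-oxodocosa-2,12-dien-10-ynal | CCCCCCCCC/C=C/C#CCCCC(=O)CC/C=C/C=O | intermediate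
13 | 2,3-dimethylbut-2-ene | CC(C)=C(C)C | starting material
14 | acetone O-oxide | CC(C)=[O+][O-] | intermediate (not isolated)
15 | 2-methoxypropan-2-yl hydroperoxide | COC(C)(C)OO | intermediate
16 | (3S,12E)-3-[(2-methoxypropan-2-yl)peroxy]-6-oxodocos-12-en-10-ynal | CCCCCCCCC/C=C/C#CCCCC(=O)CC[C@@H](CC=O)OOC(C)(C)OC | intermediate (not isolated)
17 | (3S,12E)-3-[(2-methoxypropan-2-yl)peroxy]-6-oxodocos-12-en-10-ynoic acid | CCCCCCCCC/C=C/C#CCCCC(=O)CC[C@@H](CC(=O)O)OOC(C)(C)OC | intermediate
18 | (3S,12E)-3-hydroperoxy-6-oxodocos-12-en-10-ynoic acid | CCCCCCCCC/C=C/C#CCCCC(=O)CC[C@@H](CC(=O)O)OO | intermediate (not isolated)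
19 | 2-[(3S)-6-[(6E)-hexadec-6-en-4-yn-1-yl]-6-hydroxy-1,2-dioxan-3-yl]acetic acid (C6 epimers) | CCCCCCCCC/C=C/C#CCCCC1(O)CC[C@@H](CC(=O)O)OO1 | intermediate (not isolated)
20 | 2-[(3S,6R)-6-[(6E)-hexadec-6-en-4-yn-1-yl]-6-methoxy-1,2-dioxan-3-yl]acetic acid | CCCCCCCCC/C=C/C#CCCC[C@]1(OC)CC[C@@H](CC(=O)O)OO1 | target

**Step count**
Total: 7 steps. Longest linear sequence: 6 steps (1, 2, 3, 4, 6, 7 from undec-1-yne); step 5 is a one-step side branch.

**Three steps most likely to fail, with fallbacks**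

Step 6 (highest risk). The β-peroxy enamine may close to the 2,3-epoxy aldehyde, the enamine may add to the C6 ketone in an aldol reaction, or the ee may be modest. The fallback sets out from 10 and comes back at 20. It gives up catalyst control and uses the classical base-mediated ring closure, followed by resolution. Wittig reaction of 10 with methyl (triphenylphosphoranylidene)acetate gives methyl (2E,12E)-6-oxodocosa-2,12-dien-10-ynoate F1. HC(OMe)3 and PPTS in MeOH give the dimethyl ketal methyl (2E,12E)-6,6-dimethoxydocosa-2,12-dien-10-ynoate F2. Anhydrous ethereal H2O2 with catalytic CSA exchanges one OMe for OOH to give methyl (2E,12E)-6-hydroperoxy-6-methoxydocosa-2,12-dien-10-ynoate F3. Et2NH in CF3CH2OH closes the ring by 6-exo peroxy-Michael addition, and PPTS/MeOH equilibrates C6, giving racemic methyl 2-[(3S*,6R*)-6-[(6E)-hexadec-6-en-4-yn-1-yl]-6-methoxy-1,2-dioxan-3-yl]acetate F4. LiOH in THF/H2O at 0 °C gives racemic 2-[(3S*,6R*)-6-[(6E)-hexadec-6-en-4-yn-1-yl]-6-methoxy-1,2-dioxan-3-yl]acetic acid F5. Preparative chiral SFC then separates 20 from 2-[(3R,6S)-6-[(6E)-hexadec-6-en-4-yn-1-yl]-6-methoxy-1,2-dioxan-3-yl]acetic acid F6.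

Step 7. PPTS may be too weak to drive the hemiketal to the methyl ketal, while stronger acid in MeOH would esterify the free acid. The fallback sets out from 17 and comes back at 20. It protects the acid so that stronger acid and a dehydrating agent can be used. TMSCHN2 in toluene/MeOH gives methyl (3S,12E)-3-[(2-methoxypropan-2-yl)peroxy]-6-oxodocos-12-en-10-ynoate F7. TsOH·H2O (5 mol %) in MeOH/HC(OMe)3 runs the same cascade to give methyl 2-[(3S,6R)-6-[(6E)-hexadec-6-en-4-yn-1-yl]-6-methoxy-1,2-dioxan-3-yl]acetate F8. LiOH in THF/H2O at 0 °C (or pig-liver esterase at pH 7) then gives 20.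

Step 3. The Grignard reagent may deprotonate the nitrile α-position instead of adding, reagent 7 decomposes above about 35 °C, and the 1,4-keto aldehyde can cyclise during the acid work-up. The fallback sets out from 3 and comes back at 10. It replaces the nitrile with a Weinreb amide and isolates the acetal. Hex-5-ynoic acid, CDI and MeNHOMe·HCl give N-methoxy-N-methylhex-5-ynamide F9. Sonogashira coupling of F9 with 3 under the step 2 conditions gives (E)-N-methoxy-N-methylheptadec-7-en-5-ynamide F10. Grignard reagent 7 adds once at 0 °C through the stable chelate to give 9, now isolated and purified. A separate, monitored hydrolysis with 1 M aq HCl/THF at rt gives 10.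

**Further compounds**
F1 | step 6 | methyl (2E,12E)-6-oxodocosa-2,12-dien-10-ynoate | CCCCCCCCC/C=C/C#CCCCC(=O)CC/C=C/C(=O)OC
F2 | step 6 | methyl (2E,12E)-6,6-dimethoxydocosa-2,12-dien-10-ynoate | CCCCCCCCC/C=C/C#CCCCC(OC)(OC)CC/C=C/C(=O)OC
F3 | step 6 | methyl (2E,12E)-6-hydroperoxy-6-methoxydocosa-2,12-dien-10-ynoate | CCCCCCCCC/C=C/C#CCCCC(OC)(OO)CC/C=C/C(=O)OC
F4 | step 6 | racemic methyl 2-[(3S*,6R*)-6-[(6E)-hexadec-6-en-4-yn-1-yl]-6-methoxy-1,2-dioxan-3-yl]acetate | CCCCCCCCC/C=C/C#CCCC[C@]1(OC)CC[C@@H](CC(=O)OC)OO1.CCCCCCCCC/C=C/C#CCCC[C@@]1(OC)CC[C@H](CC(=O)OC)OO1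
F5 | step 6 | racemic 2-[(3S*,6R*)-6-[(6E)-hexadec-6-en-4-yn-1-yl]-6-methoxy-1,2-dioxan-3-yl]acetic acid | CCCCCCCCC/C=C/C#CCCC[C@]1(OC)CC[C@@H](CC(=O)O)OO1.CCCCCCCCC/C=C/C#CCCC[C@@]1(OC)CC[C@H](CC(=O)O)OO1
F6 | step 6 | 2-[(3R,6S)-6-[(6E)-hexadec-6-en-4-yn-1-yl]-6-methoxy-1,2-dioxan-3-yl]acetic acid | CCCCCCCCC/C=C/C#CCCC[C@@]1(OC)CC[C@H](CC(=O)O)OO1
F7 | step 7 | methyl (3S,12E)-3-[(2-methoxypropan-2-yl)peroxy]-6-oxodocos-12-en-10-ynoate | CCCCCCCCC/C=C/C#CCCCC(=O)CC[C@@H](CC(=O)OC)OOC(C)(C)OC
F8 | step 7 | methyl 2-[(3S,6R)-6-[(6E)-hexadec-6-en-4-yn-1-yl]-6-methoxy-1,2-dioxan-3-yl]acetate | CCCCCCCCC/C=C/C#CCCC[C@]1(OC)CC[C@@H](CC(=O)OC)OO1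
F9 | step 3 | N-methoxy-N-methylhex-5-ynamide | C#CCCCC(=O)N(C)OC
F10 | step 3 | (E)-N-methoxy-N-methylheptadec-7-en-5-ynamide | CCCCCCCCC/C=C/C#CCCCC(=O)N(C)OC
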